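**Plan**

- Retrosynthesis: the two benzyl ethers and the 8-O-methyl group are removed first. Ring A is then cut at C8–C8a and C4a–C5, and the remaining 4-pyranone at O1–C8a, C3–C4 and C2–C3. This leads back to a benzyl-protected benzoate, methyl methoxyacetate, a β-ethoxyacryloyl unit and dimethyl squarate.
- Enabling feature: in ring A each of C5, C6, C7 and C8 carries oxygen, with methoxyls on C6/C7 and para-related oxygens on C5/C8. This is the carbon–oxygen pattern of a squarate ester, and C4a–C8a is the C5=C6 alkene of a 4-pyranone (ring C).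
- Forward: ring B is bought. C2–C3 is made by crossed Claisen condensation, C3–C4 by enolate acylation, and ring C by iodine-mediated enaminone closure (O1–C8a). C4a–C5 is made by adding the pyranonyl Grignard to the squarate, and ring A closes last by thermal 4π opening/6π closure (C8–C8a).
- Methylation of the free 8-hydroxyl and hydrogenolysis finish the synthesis.
- Stereochemistry: the target has no stereogenic element. The stereocentres of intermediates 4, 7, 8, 12 and 14 are racemic and are erased by decarboxylation, enolisation or aromatisation.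

Key step: step 7

Remark: the target is achiral (no stereocentre, no configurationally stable axis), so "single enantiomer" is taken to mean the one constitution shown and no asymmetric step is needed.

**Route**

Step 1
Reactants: 1 methyl 3,5-dihydroxy-4-methoxybenzoate
Product: 2 methyl 3,5-bis(benzyloxy)-4-methoxybenzoate
Conditions: BnBr, K2CO3, DMF, 60 °C
Reagents that add atoms: benzyl bromide, BrCc1ccccc1
Why: Williamson etherification of both phenols, which carbonate deprotonates while the methyl ester stays intact; benzyl is chosen because it should survive the enolate, Grignard and thermal steps and leave by hydrogenolysis at the end.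

Step 2
Reactants: 2 methyl 3,5-bis(benzyloxy)-4-methoxybenzoate; 3 methyl methoxyacetate
Product: 4 methyl 3-[3,5-bis(benzyloxy)-4-methoxyphenyl]-2-methoxy-3-oxopropanoate (racemic)
Conditions: LDA (2.2 equiv), 3 (2.2 equiv), THF, −78 °C; then 2, −78 to 0 °C
Reagents that add atoms: none
Why: Crossed Claisen condensation in which the lithium enolate of the methoxyacetate adds to the non-enolisable aryl ester, and the acidic β-keto ester is held as its enolate by the second equivalent, which prevents a second addition.

Step 3
Reactants: 4 methyl 3-[3,5-bis(benzyloxy)-4-methoxyphenyl]-2-methoxy-3-oxopropanoate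
Product: 5 1-[3,5-bis(benzyloxy)-4-methoxyphenyl]-2-methoxyethan-1-one
Conditions: LiCl, DMSO–H2O, 130 °C
Reagents that add atoms: none
Why: Krapcho dealkoxycarbonylation, in which chloride dealkylates the β-keto methyl ester, CO2 is lost and water protonates the enolate, under near-neutral conditions that should leave the benzyl and methyl aryl ethers untouched.

Step 4
Reactants: 5 1-[3,5-bis(benzyloxy)-4-methoxyphenyl]-2-methoxyethan-1-one; 6 (E)-3-ethoxyprop-2-enoyl chloride
Product: 7 (E)-1-[3,5-bis(benzyloxy)-4-methoxyphenyl]-5-ethoxy-2-methoxypent-4-ene-1,3-dione (racemic, enolisable)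
Conditions: LiHMDS (2.2 equiv), THF, −78 °C; then 6, −78 to −20 °C
Reagents that add atoms: none
Why: C-acylation of a ketone lithium enolate with a β-alkoxyacryloyl chloride, the established first stage of γ-pyrone synthesis from ketones; the methoxymethylene is the only enolisable position of 5, and the second equivalent of base stores the diketone as its enolate.

Step 5
Reactants: 7 (E)-1-[3,5-bis(benzyloxy)-4-methoxyphenyl]-5-ethoxy-2-methoxypent-4-ene-1,3-dione
Product: 9 2-[3,5-bis(benzyloxy)-4-methoxyphenyl]-5-iodo-3-methoxy-4H-pyran-4-one, via enaminone 8 (not isolated)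
Conditions: Me2NH (2 M in THF), THF, 0 °C to rt; evaporate; I2, CHCl3, rt
Reagents that add atoms: iodine, II
Why: Addition–elimination of dimethylamine at the β-ethoxy enone gives the enaminone, and iodine-mediated enaminone cyclisation (the reaction type used to make 3-iodochromones) then iodinates its nucleophilic α-carbon, the enol oxygen of the aryl ketone closes onto the iminium carbon and dimethylamine is expelled, so iodine should reach only pyranone C5 and not the electron-rich aryl ring.

Step 6
Reactants: 9 2-[3,5-bis(benzyloxy)-4-methoxyphenyl]-5-iodo-3-methoxy-4H-pyran-4-one; 10 dimethyl squarate (3,4-dimethoxycyclobut-3-ene-1,2-dione)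
Product: 12 2-[3,5-bis(benzyloxy)-4-methoxyphenyl]-5-(1-hydroxy-2,3-dimethoxy-4-oxocyclobut-2-en-1-yl)-3-methoxy-4H-pyran-4-one (racemic), via pyranonylmagnesium chloride 11 (not isolated)
Conditions: i-PrMgCl·LiCl (1.1 equiv), THF, −78 to −50 °C; then added to 10 (1.5 equiv), THF, −78 °C
Reagents that add atoms: none
Why: Iodine–magnesium exchange on the electron-poor alkenyl iodide, analogous to the preparation of 5-magnesiated 1,3-dioxin-4-ones, should outrun conjugate addition and β-elimination of the ring oxygen at low temperature, and the alkenyl Grignard then adds 1,2 to one ketone of the squarate, as organomagnesium and organolithium reagents do with dialkyl squarates.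

Step 7
Reactants: 12 2-[3,5-bis(benzyloxy)-4-methoxyphenyl]-5-(1-hydroxy-2,3-dimethoxy-4-oxocyclobut-2-en-1-yl)-3-methoxy-4H-pyran-4-one
Product: 15 2-[3,5-bis(benzyloxy)-4-methoxyphenyl]-5,8-dihydroxy-3,6,7-trimethoxy-4H-chromen-4-one, via dienylketene 13 (not isolated), via cyclohexadienone 14 (not isolated)
Conditions: PhMe (degassed), 110 °C, Ar
Reagents that add atoms: none
Why: Heating should open the cyclobutenone by thermal conrotatory 4π cleavage of the C(=O)–C(OH) bond to dienylketene 13; the donor hydroxyl turns outward (torquoselectivity), which places the pyranone C5=C6 bond cis to the ketene. Thermal disrotatory 6π electrocyclisation of this ketene–enol–alkene triene then joins the ketene carbon to pyranone C6 and closes the six-membered carbocycle (ring A) as cyclohexadienone 14, and a proton shift from C8a to the C8 oxygen aromatises it to the hydroquinone. The closest known reaction type is the Moore rearrangement of 4-alkenyl- and 4-(hetero)aryl-4-hydroxycyclobutenones to hydroquinones, here with the enone double bond of a 4-pyranone as the alkenyl arm. The only stereocentre formed (C8a of 14) is transient and racemic, so no stereocontrol is required. The step needs outward rotation of the hydroxyl, secured by its donor character, and a single regiochemistry, secured because pyranone C6 is the only carbon the ketene terminus can reach while the other neighbour of C5 is the C4 carbonyl. Oxygen is excluded so that the electron-rich hydroquinone is not carried on to the 5,8-quinone.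

Step 8
Reactants: 15 2-[3,5-bis(benzyloxy)-4-methoxyphenyl]-5,8-dihydroxy-3,6,7-trimethoxy-4H-chromen-4-one
Product: 16 2-[3,5-bis(benzyloxy)-4-methoxyphenyl]-5-hydroxy-3,6,7,8-tetramethoxy-4H-chromen-4-one
Conditions: MeI (1.1 equiv), K2CO3, acetone (degassed), Ar, 40 °C
Reagents that add atoms: iodomethane, CI
Why: Selective Williamson O-methylation, since the 5-hydroxyl is tied up in a hydrogen bond to the C4 carbonyl and is far less acidic and nucleophilic, so one equivalent of iodomethane should alkylate only the free 8-hydroxyl, as in the classical partial methylation of 5,8-dihydroxyflavones.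

Step 9
Reactants: 16 2-[3,5-bis(benzyloxy)-4-methoxyphenyl]-5-hydroxy-3,6,7,8-tetramethoxy-4H-chromen-4-one
Product: 17 2-(3,5-dihydroxy-4-methoxyphenyl)-5-hydroxy-3,6,7,8-tetramethoxy-4H-chromen-4-one (5,3',5'-trihydroxy-3,6,7,8,4'-pentamethoxyflavone)
Conditions: H2 (1 atm), 10% Pd/C, EtOAc–MeOH, rt
Reagents that add atoms: none
Why: Catalytic hydrogenolysis of the two benzyl aryl ethers, under which the tetrasubstituted, cross-conjugated C2=C3 bond of the flavone and the methyl ethers should remain unchanged.

**Compound list**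

1 | methyl 3,5-dihydroxy-4-methoxybenzoate | COC(=O)c1cc(O)c(OC)c(O)c1 | starting material
2 | methyl 3,5-bis(benzyloxy)-4-methoxybenzoate | COC(=O)c1cc(OCc2ccccc2)c(OC)c(OCc2ccccc2)c1 | intermediate
3 | methyl methoxyacetate | COCC(=O)OC | starting material
4 | methyl 3-[3,5-bis(benzyloxy)-4-methoxyphenyl]-2-methoxy-3-oxopropanoate (racemic) | COC(=O)C(OC)C(=O)c1cc(OCc2ccccc2)c(OC)c(OCc2ccccc2)c1 | intermediate
5 | 1-[3,5-bis(benzyloxy)-4-methoxyphenyl]-2-methoxyethan-1-one | COCC(=O)c1cc(OCc2ccccc2)c(OC)c(OCc2ccccc2)c1 | intermediate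
6 | (E)-3-ethoxyprop-2-enoyl chloride | CCO/C=C/C(Cl)=O | starting material
7 | (E)-1-[3,5-bis(benzyloxy)-4-methoxyphenyl]-5-ethoxy-2-methoxypent-4-ene-1,3-dione (racemic) | CCO/C=C/C(=O)C(OC)C(=O)c1cc(OCc2ccccc2)c(OC)c(OCc2ccccc2)c1 | intermediate
8 | (E)-1-[3,5-bis(benzyloxy)-4-methoxyphenyl]-5-(dimethylamino)-2-methoxypent-4-ene-1,3-dione (racemic) | CN(C)/C=C/C(=O)C(OC)C(=O)c1cc(OCc2ccccc2)c(OC)c(OCc2ccccc2)c1 | intermediate
9 | 2-[3,5-bis(benzyloxy)-4-methoxyphenyl]-5-iodo-3-methoxy-4H-pyran-4-one | COc1c(-c2cc(OCc3ccccc3)c(OC)c(OCc3ccccc3)c2)occ(I)c1=O | intermediate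
10 | dimethyl squarate (3,4-dimethoxycyclobut-3-ene-1,2-dione) | COC1=C(OC)C(=O)C1=O | starting material
11 | {6-[3,5-bis(benzyloxy)-4-methoxyphenyl]-5-methoxy-4-oxo-4H-pyran-3-yl}magnesium chloride | COc1c(-c2cc(OCc3ccccc3)c(OC)c(OCc3ccccc3)c2)occ([Mg]Cl)c1=O | intermediate
12 | 2-[3,5-bis(benzyloxy)-4-methoxyphenyl]-5-(1-hydroxy-2,3-dimethoxy-4-oxocyclobut-2-en-1-yl)-3-methoxy-4H-pyran-4-one (racemic) | COC1=C(OC)C(O)(c2coc(-c3cc(OCc4ccccc4)c(OC)c(OCc4ccccc4)c3)c(OC)c2=O)C1=O | intermediate
13 | 2-[3,5-bis(benzyloxy)-4-methoxyphenyl]-5-[(1Z)-1-hydroxy-2,3-dimethoxy-4-oxobuta-1,3-dien-1-yl]-3-methoxy-4H-pyran-4-one | O=C=C(OC)/C(OC)=C(/O)c1coc(-c2cc(OCc3ccccc3)c(OC)c(OCc3ccccc3)c2)c(OC)c1=O | intermediate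
14 | 2-[3,5-bis(benzyloxy)-4-methoxyphenyl]-5-hydroxy-3,6,7-trimethoxy-8aH-chromene-4,8-dione (racemic at C8a) | O=C1C(OC)=C(OC)C(O)=C2C(=O)C(OC)=C(c3cc(OCc4ccccc4)c(OC)c(OCc4ccccc4)c3)OC12 | intermediate
15 | 2-[3,5-bis(benzyloxy)-4-methoxyphenyl]-5,8-dihydroxy-3,6,7-trimethoxy-4H-chromen-4-one | COc1c(-c2cc(OCc3ccccc3)c(OC)c(OCc3ccccc3)c2)oc2c(O)c(OC)c(OC)c(O)c2c1=O | intermediate
16 | 2-[3,5-bis(benzyloxy)-4-methoxyphenyl]-5-hydroxy-3,6,7,8-tetramethoxy-4H-chromen-4-one | COc1c(-c2cc(OCc3ccccc3)c(OC)c(OCc3ccccc3)c2)oc2c(OC)c(OC)c(OC)c(O)c2c1=O | intermediate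
17 | 2-(3,5-dihydroxy-4-methoxyphenyl)-5-hydroxy-3,6,7,8-tetramethoxy-4H-chromen-4-one | COc1c(O)cc(-c2oc3c(OC)c(OC)c(OC)c(O)c3c(=O)c2OC)cc1O | target

**Count**

Total steps: 9. Longest linear sequence: 9 steps (1 to 17).

**Steps most likely to fail, with fallbacks**

1. Step 6. The magnesiated pyranone carries the ring oxygen trans on the neighbouring carbon and may fragment by β-elimination (ring opening to an alkynyl ketone enolate). The exchange reagent may also add in conjugate fashion at C6 before the exchange is complete. Either process would use up the nucleophile before it meets the squarate. The fallback sets out from 9: direct insertion of zinc dust (LiCl, THF, 25 °C) into the carbon–iodine bond should give {6-[3,5-bis(benzyloxy)-4-methoxyphenyl]-5-methoxy-4-oxo-4H-pyran-3-yl}zinc iodide F1. This is a much less basic organometallic that is not expected to fragment or attack the pyranone. Its 1,2-addition to dimethyl squarate 10 would be promoted by MgCl2 as Lewis acid (magnesium-chloride-accelerated organozinc addition to carbonyl groups), and the route is rejoined at 12.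

2. Step 7. If part of the hydroxyl rotates inward, the ketene is captured by its own enol oxygen and lactonises to a butenolide. Closure onto the oxygen-bearing, electron-poor pyranone carbon may also be slow, and the free hydroquinone may oxidise during isolation (traces of quinone would be taken back by a dithionite wash). The fallback sets out from 12: silylation of the tertiary alcohol (TBSOTf, 2,6-lutidine, CH2Cl2, −78 °C) gives 2-[3,5-bis(benzyloxy)-4-methoxyphenyl]-5-{1-[(tert-butyldimethylsilyl)oxy]-2,3-dimethoxy-4-oxocyclobut-2-en-1-yl}-3-methoxy-4H-pyran-4-one F2, which cannot lactonise. The same ring opening and closure in hot toluene should then give the hydroquinone mono-silyl ether 2-[3,5-bis(benzyloxy)-4-methoxyphenyl]-5-[(tert-butyldimethylsilyl)oxy]-8-hydroxy-3,6,7-trimethoxy-4H-chromen-4-one F3, which is not a free hydroquinone. Methylation of its only free hydroxyl (MeI, K2CO3, acetone) gives 2-[3,5-bis(benzyloxy)-4-methoxyphenyl]-5-[(tert-butyldimethylsilyl)oxy]-3,6,7,8-tetramethoxy-4H-chromen-4-one F4, and TBAF in THF removes the silyl group. The route is rejoined at 16, and this path no longer depends on chelation-controlled methylation.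

3. Step 4. O-acylation of the lithium enolate by the acid chloride, or acylation of the silylamide base, would consume 5 without forming the C3–C4 bond. The fallback sets out from 5: soft enolisation (MgBr2·OEt2, i-Pr2NEt, CH2Cl2) with acetyl chloride should give by C-acylation 1-[3,5-bis(benzyloxy)-4-methoxyphenyl]-2-methoxybutane-1,3-dione F5. Condensation of its methyl group with N,N-dimethylformamide dimethyl acetal (toluene, 80 °C) would give enaminone 8, where the route is rejoined at the iodine stage of step 5.

**Further compounds**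

F1 | step 6 | {6-[3,5-bis(benzyloxy)-4-methoxyphenyl]-5-methoxy-4-oxo-4H-pyran-3-yl}zinc iodide | COc1c(-c2cc(OCc3ccccc3)c(OC)c(OCc3ccccc3)c2)occ([Zn]I)c1=O
F2 | step 7 | 2-[3,5-bis(benzyloxy)-4-methoxyphenyl]-5-{1-[(tert-butyldimethylsilyl)oxy]-2,3-dimethoxy-4-oxocyclobut-2-en-1-yl}-3-methoxy-4H-pyran-4-one (racemic) | COC1=C(OC)C(O[Si](C)(C)C(C)(C)C)(c2coc(-c3cc(OCc4ccccc4)c(OC)c(OCc4ccccc4)c3)c(OC)c2=O)C1=O
F3 | step 7 | 2-[3,5-bis(benzyloxy)-4-methoxyphenyl]-5-[(tert-butyldimethylsilyl)oxy]-8-hydroxy-3,6,7-trimethoxy-4H-chromen-4-one | COc1c(-c2cc(OCc3ccccc3)c(OC)c(OCc3ccccc3)c2)oc2c(O)c(OC)c(OC)c(O[Si](C)(C)C(C)(C)C)c2c1=O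
F4 | step 7 | 2-[3,5-bis(benzyloxy)-4-methoxyphenyl]-5-[(tert-butyldimethylsilyl)oxy]-3,6,7,8-tetramethoxy-4H-chromen-4-one | COc1c(-c2cc(OCc3ccccc3)c(OC)c(OCc3ccccc3)c2)oc2c(OC)c(OC)c(OC)c(O[Si](C)(C)C(C)(C)C)c2c1=O
F5 | step 4 | 1-[3,5-bis(benzyloxy)-4-methoxyphenyl]-2-methoxybutane-1,3-dione (racemic) | CC(=O)C(OC)C(=O)c1cc(OCc2ccccc2)c(OC)c(OCc2ccccc2)c1
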